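## Structural features

Atoms are numbered along the SMILES string, leaving out methyl carbons and the hydroxyl oxygen: C1=C2 (vinyl), C3, C4=C5(CH3), C6, C7, C8, O9, C10 to C15 (arene, C10 on O9 and C13 on C16), C16, C17(OH), C18=C19, C20 (lactam carbonyl, bound to N), C21 (ketone), C22, C23, C24(CH3), C25, C26(CH3), C27 and C28(CH3). The carbon core is a decahydrofluorene made of cyclohexane ring A (C23 to C28), cyclopentane ring B (C6, C7, C8, C23, C28) and cyclohexene ring C (C3 to C7 and C22), fused trans at C23-C28 and cis at C6-C7. A 13-membered paracyclophane (C7, C8, O9, C10, C11, C12, C13, C16, C17, C18, C19, C21, C22) bridges C8 and C22 and shares C17, C18 and C19 with a 3-acyl-5-hydroxy-3-pyrrolin-2-one. Eight of the ten stereocentres are contiguous (C3, C22, C7, C6, C28, C23, C8, C24), and on ring B the hydrogens H6, H7, H8 and H23 share one face while the C28 methyl, C5, C22 and O9 crowd the other. The fragile groups are the C17 hemiaminal (ring-chain tautomerism), the doubly activated C18=C19 acceptor, the epimerisable C22 next to the ketone and the doubly allylic H3 of the skipped diene. The real difficulty is double: the bent cyclophane with its hindered secondary alkyl aryl ether, and the ring B pentad in which C5 of ring C stands syn to the angular C28 methyl, an arrangement that a cycloaddition of a diene already attached to C28 resists because of allylic strain. The key step exploits the fact that C8, the only oxygenated carbon of ring B, lies opposite the C6-C28 bond and is flanked by two six-membered rings; this is the retron of a 4π electrocyclisation of a bis(cyclohexenyl) ketone, and conrotation then forces H6 and the C28 methyl onto opposite faces. Ring A also carries the 1,3,5-trimethyl pattern of mesitylene around C23, so it can be drawn from a flat, cheap phenol.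

## Logic of the disconnections

**41 back to 35 (through 40, 39, 38, 37, 36).**
- Bonds cut: C17-O, the second bond of C18=C19, and N-H exchanged for N-CO2t-Bu.
- Reason: the hemiaminal and the acceptor are the most fragile parts and should appear last.
- Gain: a saturated, protected β-keto lactam that tolerates base and heat.
- Demand: C19 must be functionalised regiospecifically, and the oxygenation at C17 must spare three alkenes and end in the natural configuration.

**35 back to 34.**
- Bond cut: O9-C10.
- Reason: it is the one macrocycle bond whose formation is irreversible, creates no stereocentre and keeps the C8 configuration.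
- Gain: all ring strain is removed.
- Demand: a hindered secondary alkoxide must couple intramolecularly at high dilution while the acidic C19 site stays a spectator enolate.

**34 back to 27 and 32.**
- Bond cut: C19-C21.
- Reason: this splits the molecule into the carbocyclic half and the amino acid half at a natural 1,3-dicarbonyl.
- Gain: convergence. In 27 the C8 oxygen serves both as the leaving group that activates C21 and as its own protecting group.
- Demand: a lactam enolate must add to a hindered lactone carbonyl.

**27 back to 22 (through 26, 25, 24, 23).**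
- Bonds cut: O9-C21 and C8-H, and C21 is taken back to the alcohol level.
- Reason: C8 is returned to the ketone that the key step delivers.
- Gain: one stereocentre fewer.
- Demand: hydride must attack C8 from the H7/H23 face, and the primary alcohol must be oxidised in the presence of the secondary one.

**22 back to 18 (key disconnection).**
- Bonds cut: C6-C28, C7-H and C23-H.
- In one sentence: a hydride-interrupted Nazarov electrocyclisation of 18 closes the central ring B last.
- Reason: C6-C28 joins the quaternary centre to the centre that a cycloaddition sets wrongly.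
- Gain: four contiguous stereocentres (C28, C6, C7, C23) and one ring disappear, and a tricycle falls into two monocyclic halves held only by a carbonyl.
- Demand: one sense of conrotation, and capture of the cyclised cation before it loses H6.

**18 back to 17, 12 and carbon monoxide.**
- Bonds cut: C8-C23 and C7-C8.
- Reason: C8 is a single carbon between two sp2 carbons.
- Gain: two fragments of similar size, each with two stereocentres.
- Demand: a carbonylative coupling between two hindered partners.

**12 back to 5 (through 11, 10, 9, 8, 7, 6).**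
- Bonds cut: C7-Sn, C2-C3 and C21-C22, and the C4=C5 and C6=C7 unsaturation is removed.
- Reason: C3 and C22 are the β and α carbons of a cyclohexenone whose C5 methyl directs both additions and is then erased.
- Gain: two stereocentres come from one, in a single three-component step.
- Demand: regiocontrol in two enolisations.

**5 back to 1 and 2.**
- Bonds cut: C5-C6 and C3=C22.
- Reason and gain: an annulation of two commodity chemicals under catalyst control gives the enantiomer that the terpene pool does not supply cheaply.
- Demand: facial control in the conjugate addition.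

**17 back to 13 (through 16, 15, 14).**
- The enol sulfonate is traced to a meso ketone and this to the arene.
- Reason: the methyl pattern of ring A is that of 13.
- Gain: no C-C bond has to be made for ring A.
- Demand: the diastereomers must converge on the all-equatorial ketone, and one of two enantiotopic α-hydrogens must be removed selectively.

**32 back to 28 and 29.**
- Bonds cut: C18-C19 and N-C20.
- Reason: 28 carries C16, C17, N and the iodoarene with H17 where the hydroxyl group will stand.
- Gain: a three-step homologation.
- Demand: no racemisation.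

## Other disconnections considered

**Alternative 1:** cut C3-C22 and C6-C7 together, back to the ring A tethered tetraene A1. The forward key step is an intramolecular Diels-Alder reaction to the tricyclic ester A2, followed by aryl ether formation and a late macrocyclisation. This is the plan that comes to mind first, and for this target it is mismatched on three counts.
- The cis B/C fusion from an E-dienophile needs the carbonyl-exo transition state. This runs against secondary orbital overlap and rules out Lewis acid acceleration.
- With the diene equatorial on ring A, the C6 p-orbital must point at C7. The C5=C6 bond is then forced to eclipse the axial C28-CH3 bond while the C5 methyl is cis to C28, which is severe allylic 1,3-strain. In the competing transition state C5 sits staggered between C23 and C27.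
- C22 must stand syn to O9, a C-O eclipsed rotamer rather than the C-H eclipsed one.

Nothing in A1 opposes these biases. The chosen plan obtains the same C5/CH3-28 relationship from orbital symmetry, and it is convergent where this one is linear.

**Alternative 2:** cut the same two bonds last, from the preformed cyclophane A3, so that the macrocycle is made first and the cycloaddition runs across its C7=C22 bond to give 41 directly.
- The tether C28-C23-C8 is unchanged, and with it the allylic strain argument.
- The macrocycle decides which face of C7=C22 is open but not which face of the diene reacts.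
- C18=C19, flanked by two carbonyls, is the better dienophile and would have to be masked.
- A3 packs an arene, two E-alkenes and a lactam into 13 atoms, so its closure is at least as hard as that of 35. It would also have to be done on a heat- and acid-sensitive triene.

**Alternative 3:** cut C18=C19 transannularly, back to the 14-membered macrolactam aldehyde A4, closed at N-C20. The forward key step is a transannular Knoevenagel condensation that contracts the 14-membered ring to the 13-membered and the five-membered rings and leads to 39.
- It addresses only the ring strain. The tricycle with its pentad still needs a key step of its own.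
- A4 holds a configurationally labile α-amino aldehyde under the basic conditions of the condensation.
- The aryl ether has to be made earlier and intermolecularly.
- No step is saved at the end, since 39 still has to be oxygenated.

Key step: step 11

Assumption: the absolute sense of the two reagent-controlled steps (1 and 9) is assigned from the usual shielding models, the mirror-image catalyst or amide being equally available should the sense be reversed, and the natural C17 configuration is taken to be the more stable hemiaminal epimer within the macrocycle.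

## Steps

Step 1
Reactants: 1 tert-butyl acetoacetate; 2 (E)-crotonaldehyde
Product: 5 (S)-5-methylcyclohex-2-en-1-one, via Michael adduct 3 (not isolated), via cyclohexenone ester 4 (not isolated)
Conditions: (R)-2-[bis(3,5-bis(trifluoromethyl)phenyl)(trimethylsilyloxy)methyl]pyrrolidine (10 mol %), neat, rt; then p-TsOH·H2O (20 mol %), toluene, 80 °C
Reagents that add atoms: none
Why: Iminium-catalysed Michael addition, then acid-promoted intramolecular aldol condensation, tert-butyl ester cleavage and decarboxylation (organocatalytic Robinson-type annulation); the bulky silyloxydiarylmethyl group shields one face of the E-iminium ion, so the carbon that becomes C5 should be set as S.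

Step 2
Reactants: 5 (S)-5-methylcyclohex-2-en-1-one
Product: 7 (2S,3R,5S)-2-(hydroxymethyl)-5-methyl-3-vinylcyclohexan-1-one, via magnesium enolate 6 (not isolated)
Conditions: CH2=CHMgBr, CuBr·SMe2 (10 mol %), THF/Me2S, -78 °C; then monomeric HCHO in THF, -78 to -40 °C
Reagents that add atoms: vinylmagnesium bromide C=C[Mg]Br; formaldehyde C=O
Why: Copper-catalysed conjugate addition followed by aldol trapping of the enolate; axial attack anti to the C5 methyl sets C3 (3,5-trans), and formaldehyde approaches anti to the new vinyl group to set C22 (2,3-trans), which is also the more stable arrangement.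

Step 3
Reactants: 7 (2S,3R,5S)-2-(hydroxymethyl)-5-methyl-3-vinylcyclohexan-1-one
Product: 8 (2S,3R,5S)-2-[(tert-butyldiphenylsilyloxy)methyl]-5-methyl-3-vinylcyclohexan-1-one
Conditions: t-BuPh2SiCl, imidazole, CH2Cl2, 0 °C
Reagents that add atoms: tert-butyl(chloro)diphenylsilane CC(C)(C)[Si](Cl)(c1ccccc1)c1ccccc1
Why: Standard silylation carried out at once, so that the β-hydroxy ketone can neither dehydrate nor undergo retro-aldol cleavage; the bulky acid-stable silyl ether is chosen to survive the Lewis acid of step 11.

Step 4
Reactants: 8 (2S,3R,5S)-2-[(tert-butyldiphenylsilyloxy)methyl]-5-methyl-3-vinylcyclohexan-1-one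
Product: 10 (5R,6S)-6-[(tert-butyldiphenylsilyloxy)methyl]-3-methyl-5-vinylcyclohex-2-en-1-one, via trimethylsilyl enol ether 9 (not isolated)
Conditions: LiN(i-Pr)2, Me3SiCl, THF, -78 °C; then Pd(OAc)2 (1.0 equiv), MeCN, rt
Reagents that add atoms: none
Why: Saegusa-Ito oxidation; kinetic deprotonation takes the unhindered CH2 (C6) rather than the substituted C22, and dehydrosilylation by divalent palladium gives the C5=C6 enone, erasing the C5 stereocentre once it has done its work.

Step 5
Reactants: 10 (5R,6S)-6-[(tert-butyldiphenylsilyloxy)methyl]-3-methyl-5-vinylcyclohex-2-en-1-one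
Product: 11 (5S,6S)-6-[(tert-butyldiphenylsilyloxy)methyl]-3-methyl-5-vinylcyclohexa-1,3-dien-1-yl trifluoromethanesulfonate
Conditions: Tf2O, 2,6-di-tert-butyl-4-methylpyridine, CH2Cl2, 0 °C to rt
Reagents that add atoms: trifluoromethanesulfonic anhydride O=S(=O)(OS(=O)(=O)C(F)(F)F)C(F)(F)F
Why: O-sulfonylation of the enone and loss of the γ-proton at C4 should give the linearly conjugated dienyl triflate, the course known for steroidal enones under these conditions; the endocyclic trisubstituted C4=C5 bond is the most stable of the possible dienes, and C3 and C22 are untouched.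

Step 6
Reactants: 11 (5S,6S)-6-[(tert-butyldiphenylsilyloxy)methyl]-3-methyl-5-vinylcyclohexa-1,3-dien-1-yl trifluoromethanesulfonate
Product: 12 [(5S,6S)-6-[(tert-butyldiphenylsilyloxy)methyl]-3-methyl-5-vinylcyclohexa-1,3-dien-1-yl]trimethylstannane
Conditions: Me3SnSnMe3, Pd(PPh3)4 (5 mol %), LiCl, THF, 60 °C
Reagents that add atoms: hexamethylditin C[Sn](C)(C)[Sn](C)(C)C
Why: Palladium-catalysed stannylation of an alkenyl triflate (Stille-type coupling with a distannane), which keeps the position and geometry of the diene; the temperature stays well below that of 1,5-hydrogen shifts in cyclohexadienes.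

Step 7
Reactants: 13 2,4,6-trimethylphenol
Product: 14 2,4,6-trimethylcyclohexan-1-ol (mixture of diastereomers)
Conditions: H2 (60 bar), 5 % Rh/Al2O3, i-PrOH, 80 °C
Reagents that add atoms: none
Why: Heterogeneous arene hydrogenation (dearomatisation) delivers all six ring A carbons and its three methyl groups in one operation; the diastereomer mixture is of no consequence because step 8 is stereoconvergent.

Step 8
Reactants: 14 2,4,6-trimethylcyclohexan-1-ol (mixture of diastereomers)
Product: 15 all-cis-2,4,6-trimethylcyclohexan-1-one (meso)
Conditions: aq NaOCl, AcOH, 15-25 °C; then NaOMe (cat.), MeOH, rt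
Reagents that add atoms: none
Why: Hypochlorite oxidation of a secondary alcohol, then base equilibration of both α-centres through the enolate, which should funnel every diastereomer into the all-equatorial meso ketone.

Step 9
Reactants: 15 all-cis-2,4,6-trimethylcyclohexan-1-one (meso)
Product: 17 (4R,6S)-2,4,6-trimethylcyclohex-1-en-1-yl trifluoromethanesulfonate, via lithium enolate 16 (not isolated)
Conditions: (S,S)-bis(1-phenylethyl)amine, n-BuLi, LiCl, THF, -78 °C; then PhNTf2, -78 °C to rt
Reagents that add atoms: N-phenylbis(trifluoromethanesulfonimide) O=S(=O)(N(c1ccccc1)S(=O)(=O)C(F)(F)F)C(F)(F)F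
Why: Enantioselective deprotonation of a meso ketone by a C2-symmetric chiral lithium amide, for which cis-2,6-dimethylcyclohexanone is the prototype substrate; removal of one of the two enantiotopic axial α-hydrogens leaves C24 and C26 as defined centres, and O-sulfonylation fixes the C23=C28 double bond.

Step 10
Reactants: 17 (4R,6S)-2,4,6-trimethylcyclohex-1-en-1-yl trifluoromethanesulfonate; 12 [(5S,6S)-6-[(tert-butyldiphenylsilyloxy)methyl]-3-methyl-5-vinylcyclohexa-1,3-dien-1-yl]trimethylstannane
Product: 18 ring A/ring C trienone (C8 ketone between C23=C28 and C7=C6-C5=C4; C21 as CH2OSiPh2t-Bu; C3 C22 C24 C26 as in 41)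
Conditions: CO (3 bar), Pd(PPh3)4 (5 mol %), LiCl, THF, 55 °C
Reagents that add atoms: carbon monoxide [C-]#[O+]
Why: Carbonylative Stille coupling, the classical entry to divinyl ketones: oxidative addition of the triflate to zerovalent palladium, CO insertion, then transmetalation from tin; CO pressure favours the acylpalladium species over direct coupling, and no stereocentre is involved.

Step 11
Reactants: 18 ring A/ring C trienone (C8 ketone between C23=C28 and C7=C6-C5=C4; C21 as CH2OSiPh2t-Bu; C3 C22 C24 C26 as in 41)
Product: 22 tricyclic C8 ketone (rings A B C; C21 as CH2OSiPh2t-Bu; C3 C6 C7 C22 C23 C24 C26 C28 as in 41), via BF3 complex 19 (not isolated), via oxyallyl cation 20 (not isolated), via triethylsilyl enol ether 21 (not isolated)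
Conditions: BF3·OEt2 (1.2 equiv), Et3SiH (5 equiv), CH2Cl2, -78 to -20 °C; then 1 M HCl, THF, 0 °C, short contact
Reagents that add atoms: none
Why: BF3 binds the C8 carbonyl (19), and the 3-oxypentadienyl cation C28=C23-C8-C7=C6 undergoes a thermal conrotatory 4π electrocyclisation that forms C6-C28 and closes ring B, the only ring closed (five-membered, electrocyclic mode), to give oxyallyl cation 20, which Et3SiH intercepts; this is the reductive (hydride-interrupted) Nazarov cyclisation, and the parent bis(cyclohexenyl) ketone is the textbook case of the conrotatory course. Rings A and C hold C27 and C5 outside and CH3-28 and H6 inside on the two termini, so conrotation must put CH3-28 and H6 on opposite faces of ring B, that is C5 syn to the angular methyl, by orbital symmetry rather than by steric preference. The sense of rotation sets C28 and C6 relative to the existing centres: ring B is flat in 20, so CH3-28 has to become axial on ring A, and only the rotation that places it anti to the equatorial C24 and C26 methyls avoids a syn-diaxial methyl array, while the same rotation bonds C6 on the face opposite the C22 side chain, so the two fragments are matched. Hydride should attack the less hindered terminus C7 from the H6 face, away from C5 and CH3-28, which sets C7 with the cis B/C fusion and gives 21. Hydrolysis then protonates C23 axially on ring A, anti to the adjacent axial CH3-28, which sets C23 with the trans A/B fusion under kinetic control, and the ketone is reduced without delay because the cis A/B epimer is probably the more stable. The step needs cyclisation and capture to outrun loss of H6 and a 1,2-methyl shift: substitution at both α-carbons favours the reactive U-shaped conformer, the C4=C5 bond only extends the cation and cannot close a ring for geometric reasons, and excess silane at low temperature serves the capture.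

Step 12
Reactants: 22 tricyclic C8 ketone (rings A B C; C21 as CH2OSiPh2t-Bu; C3 C6 C7 C22 C23 C24 C26 C28 as in 41)
Product: 23 tricyclic C8 alcohol (hydroxyl on the face of CH3-28 and C22 as O9 in 41; C21 as CH2OSiPh2t-Bu)
Conditions: NaBH4, CeCl3·7H2O, MeOH/THF, -40 °C
Reagents that add atoms: none
Why: Luche reduction under nearly neutral conditions that should not epimerise C23 or C7; hydride comes from the open face that carries only H7 and H23, the other being covered by ring C, C22 and CH3-28, so the hydroxyl group takes the O9 configuration.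

Step 13
Reactants: 23 tricyclic C8 alcohol (hydroxyl on the face of CH3-28 and C22 as O9 in 41; C21 as CH2OSiPh2t-Bu)
Product: 24 tricyclic C8/C21 diol
Conditions: Bu4NF, THF, rt
Reagents that add atoms: none
Why: Fluoride cleavage of the silyl ether; no other group in the molecule is sensitive to fluoride.

Step 14
Reactants: 24 tricyclic C8/C21 diol
Product: 27 tetracyclic γ-lactone (C21 carbonyl bound to the C8 oxygen), via hydroxy aldehyde 25 (not isolated), via lactol 26 (not isolated)
Conditions: TEMPO (20 mol %), PhI(OAc)2 (2.5 equiv), CH2Cl2, rt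
Reagents that add atoms: none
Why: Oxoammonium oxidation selects the primary alcohol, the aldehyde is trapped by the neighbouring C8 hydroxyl as a five-membered lactol, and this is oxidised further (oxidative lactonisation of a 1,4-diol); the two hydroxyl groups are thus told apart without protecting groups, C21 is activated and the alkenes are spared.

Step 15
Reactants: 28 N-Boc-4-iodo-L-phenylalanine; 29 2,2-dimethyl-1,3-dioxane-4,6-dione
Product: 30 (S)-5-[2-(tert-butoxycarbonylamino)-3-(4-iodophenyl)propanoyl]-2,2-dimethyl-1,3-dioxane-4,6-dione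
Conditions: EDC·HCl, DMAP, CH2Cl2, 0 °C to rt
Reagents that add atoms: none
Why: Carbodiimide-mediated C-acylation of the cyclic malonate, a standard two-carbon homologation of protected amino acids that proceeds without racemisation.

Step 16
Reactants: 30 (S)-5-[2-(tert-butoxycarbonylamino)-3-(4-iodophenyl)propanoyl]-2,2-dimethyl-1,3-dioxane-4,6-dione
Product: 31 (R)-5-[2-(tert-butoxycarbonylamino)-3-(4-iodophenyl)propyl]-2,2-dimethyl-1,3-dioxane-4,6-dione
Conditions: NaBH4, AcOH, CH2Cl2, 0 °C
Reagents that add atoms: none
Why: Acyloxyborohydride reduction of the enolised acyl group to CH2 (C18) by way of the alkylidene malonate; the aryl iodide and the carbamate are inert, and the descriptor changes only through the priority rules.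

Step 17
Reactants: 31 (R)-5-[2-(tert-butoxycarbonylamino)-3-(4-iodophenyl)propyl]-2,2-dimethyl-1,3-dioxane-4,6-dione
Product: 32 tert-butyl (R)-2-(4-iodobenzyl)-5-oxopyrrolidine-1-carboxylate
Conditions: toluene, 110 °C
Reagents that add atoms: none
Why: Thermal decarboxylative lactamisation, in which the carbamate nitrogen captures one carbonyl of the dioxanedione with loss of acetone and CO2; H17 stands where the hydroxyl group of 41 will stand.

Step 18
Reactants: 32 tert-butyl (R)-2-(4-iodobenzyl)-5-oxopyrrolidine-1-carboxylate; 27 tetracyclic γ-lactone (C21 carbonyl bound to the C8 oxygen)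
Product: 34 seco hydroxy β-keto lactam (C19-C21 bond made; free C8 hydroxyl; aryl iodide; C19 epimers), via lithium enolate 33 (not isolated)
Conditions: 32 (2.2 equiv), LiN(SiMe3)2 (2.2 equiv), THF, -78 °C; then 27, -78 to -20 °C; AcOH quench
Reagents that add atoms: none
Why: Crossed Claisen condensation of a lactam enolate with a lactone; the second equivalent of enolate deprotonates the β-keto lactam and drives the equilibrium, and the same event releases the C8 alkoxide needed in step 19, while C22 keeps its more stable trans arrangement.

Step 19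
Reactants: 34 seco hydroxy β-keto lactam (C19-C21 bond made; free C8 hydroxyl; aryl iodide; C19 epimers)
Product: 35 13-membered paracyclophane N-Boc β-keto lactam (O9-C10 bond made; H17 in place of the hydroxyl group)
Conditions: CuI (20 mol %), 3,4,7,8-tetramethyl-1,10-phenanthroline (40 mol %), Cs2CO3 (3 equiv), 4 Å MS, toluene (1 mM, slow addition), 90 °C
Reagents that add atoms: none
Why: Intramolecular Ullmann-type copper-catalysed C-O coupling of an aryl iodide with a secondary alcohol; the bond is formed irreversibly at oxygen, so C8 keeps its configuration, and the β-keto lactam is held as its enolate, which shields C21 from retro-Claisen attack by the alkoxide.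

Step 20
Reactants: 35 13-membered paracyclophane N-Boc β-keto lactam (O9-C10 bond made; H17 in place of the hydroxyl group)
Product: 38 N-Boc 3-acyl-3-pyrrolin-2-one macrocycle (C18=C19), via selenide 36 (not isolated), via selenoxide 37 (not isolated)
Conditions: LiN(SiMe3)2, THF, -78 °C; PhSeCl; then mCPBA (1.0 equiv), CH2Cl2, -78 to 0 °C
Reagents that add atoms: none
Why: α-Selenenylation of the preformed enolate at C19, the only strongly acidic carbon, followed by selenoxide syn-elimination, which can only run towards C18; selenium is oxidised far faster than the alkenes at -78 °C, and a peracid avoids nucleophilic epoxidation of the new acceptor.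

Step 21
Reactants: 38 N-Boc 3-acyl-3-pyrrolin-2-one macrocycle (C18=C19)
Product: 39 N-H 3-acyl-3-pyrrolin-2-one macrocycle (17-deoxy compound)
Conditions: TFA/CH2Cl2 (1:4), 0 °C
Reagents that add atoms: none
Why: Acidolysis of the tert-butyl carbamate; the secondary alkyl aryl ether and the alkenes should tolerate short exposure at 0 °C.

Step 22
Reactants: 39 N-H 3-acyl-3-pyrrolin-2-one macrocycle (17-deoxy compound)
Product: 41 target CNP0151253.2, via hydroperoxide 40 (not isolated)
Conditions: O2 (1 bar), Cs2CO3 (0.2 equiv), THF, 0 °C; then Me2S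
Reagents that add atoms: dioxygen O=O
Why: Base-mediated autoxidation: deprotonation at C17 gives the electron-rich 2-oxidopyrrole, which takes up triplet oxygen at C17, and the sulfide reduces the hydroperoxide, isolated alkenes being inert to these reagents. Oxygen should enter from the outer face of the macrocycle, and the hemiaminal can also equilibrate through the ring-opened keto amide to its more stable epimer.

## Compound list

1 | tert-butyl acetoacetate | CC(=O)CC(=O)OC(C)(C)C | starting material
2 | (E)-crotonaldehyde | C/C=C/C=O | starting material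
3 | tert-butyl (3S)-2-acetyl-3-methyl-5-oxopentanoate | CC(=O)C(C(=O)OC(C)(C)C)[C@@H](C)CC=O | intermediate
4 | tert-butyl (6S)-6-methyl-2-oxocyclohex-3-ene-1-carboxylate | O=C1C=CC[C@H](C)C1C(=O)OC(C)(C)C | intermediate
5 | (S)-5-methylcyclohex-2-en-1-one | O=C1C=CC[C@H](C)C1 | intermediate
6 | bromomagnesium enolate of 3,5-trans-5-methyl-3-vinylcyclohexanone | C=C[C@H]1C[C@H](C)CC(O[Mg]Br)=C1 | intermediate
7 | (2S,3R,5S)-2-(hydroxymethyl)-5-methyl-3-vinylcyclohexan-1-one | C=C[C@H]1C[C@H](C)CC(=O)[C@@H]1CO | intermediate
8 | (2S,3R,5S)-2-[(tert-butyldiphenylsilyloxy)methyl]-5-methyl-3-vinylcyclohexan-1-one | C=C[C@H]1C[C@H](C)CC(=O)[C@@H]1CO[Si](c1ccccc1)(c1ccccc1)C(C)(C)C | intermediate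
9 | kinetic trimethylsilyl enol ether of 8 (C6=C7) | C=C[C@H]1C[C@H](C)C=C(O[Si](C)(C)C)[C@@H]1CO[Si](c1ccccc1)(c1ccccc1)C(C)(C)C | intermediate
10 | (5R,6S)-6-[(tert-butyldiphenylsilyloxy)methyl]-3-methyl-5-vinylcyclohex-2-en-1-one | C=C[C@H]1CC(C)=CC(=O)[C@@H]1CO[Si](c1ccccc1)(c1ccccc1)C(C)(C)C | intermediate
11 | (5S,6S)-6-[(tert-butyldiphenylsilyloxy)methyl]-3-methyl-5-vinylcyclohexa-1,3-dien-1-yl trifluoromethanesulfonate | C=C[C@H]1C=C(C)C=C(OS(=O)(=O)C(F)(F)F)[C@@H]1CO[Si](c1ccccc1)(c1ccccc1)C(C)(C)C | intermediate
12 | [(5S,6S)-6-[(tert-butyldiphenylsilyloxy)methyl]-3-methyl-5-vinylcyclohexa-1,3-dien-1-yl]trimethylstannane | C=C[C@H]1C=C(C)C=C([Sn](C)(C)C)[C@@H]1CO[Si](c1ccccc1)(c1ccccc1)C(C)(C)C | intermediate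
13 | 2,4,6-trimethylphenol | Cc1cc(C)c(O)c(C)c1 | starting material
14 | 2,4,6-trimethylcyclohexan-1-ol (diastereomer mixture) | CC1CC(C)C(O)C(C)C1 | intermediate
15 | all-cis-2,4,6-trimethylcyclohexan-1-one (meso) | O=C1[C@H](C)C[C@H](C)C[C@@H]1C | intermediate
16 | lithium (4R,6S)-2,4,6-trimethylcyclohex-1-en-1-olate | [Li]OC1=C(C)C[C@H](C)C[C@@H]1C | intermediate
17 | (4R,6S)-2,4,6-trimethylcyclohex-1-en-1-yl trifluoromethanesulfonate | FC(F)(F)S(=O)(=O)OC1=C(C)C[C@H](C)C[C@@H]1C | intermediate
18 | ring A/ring C trienone (C8 ketone) | C=C[C@H]1C=C(C)C=C([C@@H]1CO[Si](c1ccccc1)(c1ccccc1)C(C)(C)C)C(=O)C1=C(C)C[C@H](C)C[C@@H]1C | intermediate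
19 | BF3 complex of 18 | C=C[C@H]1C=C(C)C=C([C@@H]1CO[Si](c1ccccc1)(c1ccccc1)C(C)(C)C)C(=[O+][B-](F)(F)F)C1=C(C)C[C@H](C)C[C@@H]1C | intermediate
20 | ring B oxyallyl cation (trifluoroborate zwitterion; one resonance form) | C=C[C@H]1C=C(C)[C@@H]2C([C@@H]1CO[Si](c1ccccc1)(c1ccccc1)C(C)(C)C)=C(O[B-](F)(F)F)[C+]3[C@@H](C)C[C@@H](C)C[C@]32C | intermediate
21 | C8=C23 triethylsilyl enol ether | C=C[C@H]1C=C(C)[C@@H]2[C@H]([C@@H]1CO[Si](c1ccccc1)(c1ccccc1)C(C)(C)C)C(O[Si](CC)(CC)CC)=C3[C@@H](C)C[C@@H](C)C[C@]32C | intermediate
22 | tricyclic C8 ketone | C=C[C@H]1C=C(C)[C@@H]2[C@H]([C@@H]1CO[Si](c1ccccc1)(c1ccccc1)C(C)(C)C)C(=O)[C@@H]3[C@@H](C)C[C@@H](C)C[C@]32C | intermediate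
23 | tricyclic C8 alcohol | C=C[C@H]1C=C(C)[C@@H]2[C@H]([C@@H]1CO[Si](c1ccccc1)(c1ccccc1)C(C)(C)C)[C@H](O)[C@@H]3[C@@H](C)C[C@@H](C)C[C@]32C | intermediate
24 | tricyclic C8/C21 diol | C=C[C@H]1C=C(C)[C@@H]2[C@H]([C@@H]1CO)[C@H](O)[C@@H]3[C@@H](C)C[C@@H](C)C[C@]32C | intermediate
25 | C8-hydroxy C21-aldehyde | C=C[C@H]1C=C(C)[C@@H]2[C@H]([C@@H]1C=O)[C@H](O)[C@@H]3[C@@H](C)C[C@@H](C)C[C@]32C | intermediate
26 | tetracyclic lactol (C21 anomers) | C=C[C@H]1C=C(C)[C@@H]2[C@@H]3[C@@H]1C(O)O[C@@H]3[C@@H]4[C@@H](C)C[C@@H](C)C[C@]42C | intermediate
27 | tetracyclic γ-lactone | C=C[C@H]1C=C(C)[C@@H]2[C@@H]3[C@@H]1C(=O)O[C@@H]3[C@@H]4[C@@H](C)C[C@@H](C)C[C@]42C | intermediate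
28 | N-Boc-4-iodo-L-phenylalanine | CC(C)(C)OC(=O)N[C@@H](Cc1ccc(I)cc1)C(=O)O | starting material
29 | 2,2-dimethyl-1,3-dioxane-4,6-dione | CC1(C)OC(=O)CC(=O)O1 | starting material
30 | (S)-5-[2-(Boc-amino)-3-(4-iodophenyl)propanoyl]-2,2-dimethyl-1,3-dioxane-4,6-dione | CC1(C)OC(=O)C(C(=O)[C@H](Cc2ccc(I)cc2)NC(=O)OC(C)(C)C)C(=O)O1 | intermediate
31 | (R)-5-[2-(Boc-amino)-3-(4-iodophenyl)propyl]-2,2-dimethyl-1,3-dioxane-4,6-dione | CC1(C)OC(=O)C(C[C@H](Cc2ccc(I)cc2)NC(=O)OC(C)(C)C)C(=O)O1 | intermediate
32 | tert-butyl (R)-2-(4-iodobenzyl)-5-oxopyrrolidine-1-carboxylate | O=C1CC[C@H](Cc2ccc(I)cc2)N1C(=O)OC(C)(C)C | intermediate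
33 | lithium enolate of 32 | [Li]OC1=CC[C@H](Cc2ccc(I)cc2)N1C(=O)OC(C)(C)C | intermediate
34 | seco hydroxy β-keto lactam | C=C[C@H]1C=C(C)[C@@H]2[C@H]([C@@H]1C(=O)C4C[C@H](Cc5ccc(I)cc5)N(C(=O)OC(C)(C)C)C4=O)[C@H](O)[C@@H]3[C@@H](C)C[C@@H](C)C[C@]32C | intermediate
35 | paracyclophane N-Boc β-keto lactam | C=C[C@H]1C=C(C)[C@@H]2[C@H]3[C@H](Oc4ccc(cc4)C[C@H]4CC(C(=O)N4C(=O)OC(C)(C)C)C(=O)[C@H]13)[C@@H]1[C@@H](C)C[C@@H](C)C[C@]12C | intermediate
36 | C19 phenyl selenide | C=C[C@H]1C=C(C)[C@@H]2[C@H]3[C@H](Oc4ccc(cc4)C[C@H]4CC([Se]c5ccccc5)(C(=O)N4C(=O)OC(C)(C)C)C(=O)[C@H]13)[C@@H]1[C@@H](C)C[C@@H](C)C[C@]12C | intermediate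
37 | C19 phenyl selenoxide | C=C[C@H]1C=C(C)[C@@H]2[C@H]3[C@H](Oc4ccc(cc4)C[C@H]4CC([Se](=O)c5ccccc5)(C(=O)N4C(=O)OC(C)(C)C)C(=O)[C@H]13)[C@@H]1[C@@H](C)C[C@@H](C)C[C@]12C | intermediate
38 | N-Boc 3-acyl-3-pyrrolin-2-one macrocycle | C=C[C@H]1C=C(C)[C@@H]2[C@H]3[C@H](Oc4ccc(cc4)C[C@H]4C=C(C(=O)N4C(=O)OC(C)(C)C)C(=O)[C@H]13)[C@@H]1[C@@H](C)C[C@@H](C)C[C@]12C | intermediate
39 | N-H 3-acyl-3-pyrrolin-2-one macrocycle (17-deoxy compound) | C=C[C@H]1C=C(C)[C@@H]2[C@H]3[C@H](Oc4ccc(cc4)C[C@H]4C=C(C(=O)N4)C(=O)[C@H]13)[C@@H]1[C@@H](C)C[C@@H](C)C[C@]12C | intermediate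
40 | C17 hydroperoxide | C=C[C@H]1C=C(C)[C@@H]2[C@H]3[C@H](Oc4ccc(cc4)C[C@@]4(OO)C=C(C(=O)N4)C(=O)[C@H]13)[C@@H]1[C@@H](C)C[C@@H](C)C[C@]12C | intermediate
41 | CNP0151253.2 | C=C[C@H]1C=C(C)[C@@H]2[C@H]3[C@H](Oc4ccc(cc4)C[C@@]4(O)C=C(C(=O)N4)C(=O)[C@H]13)[C@@H]1[C@@H](C)C[C@@H](C)C[C@]12C | target

## Step count and least certain steps

Total: 22 steps. Longest linear sequence: 16 steps (1 to 6, 10 to 14, 18 to 22).

**Step 11 (key step).**
- What may go wrong: loss of H6 from the cyclised cation, which would lead into full conjugation with C4=C5, or a 1,2-shift of the C28 methyl to C23, may be faster than intermolecular hydride transfer to a fully substituted terminus. The opposite sense of conrotation may compete if the transition state is too early to feel the axial methyl penalty. C23 may epimerise during hydrolysis towards the cis A/B ketone.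
- Fallback: make the hydride transfer intramolecular. It sets out from 18. Bu4NF gives the primary alcohol F1, and i-Pr2SiHCl with imidazole gives the diisopropylsilyl ether F2, whose Si-H bond can reach C7 through a six-membered array on the H6 face. BF3·OEt2 then triggers the same electrocyclisation. The hydride is handed to C7 from within, and silicon is caught by the C8 oxygen to give the cyclic silyl enol ether F3. Buffered fluoride releases the keto alcohol F4, and NaBH4/CeCl3·7H2O reduces it to 24, where the route is rejoined.

**Step 5.**
- What may go wrong: the hindered pyridine acts under kinetic control. Proton loss from the C5 methyl (exocyclic diene) or from C22 (cross-conjugated diene, with loss of a stereocentre) may compete with loss of H4.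
- Fallback: put the regiochemistry under thermodynamic control before the sulfonate is introduced. It sets out from 10. Me3SiI and (Me3Si)2NH under equilibrating conditions give the linear trimethylsilyl dienol ether F5. MeLi releases the lithium dienolate regiospecifically, and PhNTf2 converts it into 11.

**Step 10.**
- What may go wrong: transmetalation from a hindered stannane to a hindered acylpalladium species may be slow. Direct coupling without CO insertion, protodestannylation or homocoupling could then take over.
- Fallback: form the two bonds to C8 one at a time. It sets out from 17, which is formylated (CO, Bu3SnH, Pd(PPh3)4) to the enal F6. Tin-lithium exchange on 12 with MeLi gives the dienyllithium, which adds to F6 to give the bis-allylic alcohol F7. MnO2 oxidises F7 to 18.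

**Step 18.**
- What may go wrong: addition to the hindered lactone carbonyl may be slower than decay of the N-Boc lactam enolate (carbamate migration, self-condensation). The adduct may also revert before it is deprotonated.
- Fallback: exchange the lactone for an open acyl donor whose tetrahedral adduct is chelated and cannot revert. It sets out from 27, which MeNH(OMe)·HCl and i-PrMgCl open to the hydroxy N-methoxy-N-methylamide F8. An excess of 33 acylates on F8 to give 34.

**Step 19.**
- What may go wrong: strain in the closing ring and the hindered alkoxide may let reduction of the C-I bond, intermolecular coupling, thermal loss of the carbamate or sequestration of copper by the β-dicarbonyl enolate win over cyclisation.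
- Fallback: change the ring-closing bond from O9-C10 to C19-C21. It sets out from 23 and 32, which are joined intermolecularly under the same copper catalysis at normal concentration to give the aryl ether F9. Bu4NF gives the alcohol F10, and Dess-Martin oxidation gives the aldehyde F11. LiN(SiMe3)2 at high dilution closes the ring by an intramolecular aldol addition to the β-hydroxy lactam F12, and a second Dess-Martin oxidation gives 35.

## Further compounds

F1 | step 11 | trienone with free C21 hydroxyl | C=C[C@H]1C=C(C)C=C([C@@H]1CO)C(=O)C1=C(C)C[C@H](C)C[C@@H]1C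
F2 | step 11 | trienone C21 diisopropylsilyl (Si-H) ether | C=C[C@H]1C=C(C)C=C([C@@H]1CO[SiH](C(C)C)C(C)C)C(=O)C1=C(C)C[C@H](C)C[C@@H]1C
F3 | step 11 | cyclic diisopropylsilylene C8 enol/C21 ether (C8=C23) | C=C[C@H]1C=C(C)[C@@H]2[C@@H]3[C@@H]1CO[Si](C(C)C)(C(C)C)OC3=C4[C@@H](C)C[C@@H](C)C[C@]42C
F4 | step 11 | tricyclic C8 ketone with free C21 hydroxyl | C=C[C@H]1C=C(C)[C@@H]2[C@H]([C@@H]1CO)C(=O)[C@@H]3[C@@H](C)C[C@@H](C)C[C@]32C
F5 | step 5 | linear trimethylsilyl dienol ether of 10 | C=C[C@H]1C=C(C)C=C(O[Si](C)(C)C)[C@@H]1CO[Si](c1ccccc1)(c1ccccc1)C(C)(C)C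
F6 | step 10 | (4R,6S)-2,4,6-trimethylcyclohex-1-ene-1-carbaldehyde | O=CC1=C(C)C[C@H](C)C[C@@H]1C
F7 | step 10 | bis-allylic C8 alcohol (C8 epimers) | C=C[C@H]1C=C(C)C=C([C@@H]1CO[Si](c1ccccc1)(c1ccccc1)C(C)(C)C)C(O)C1=C(C)C[C@H](C)C[C@@H]1C
F8 | step 18 | C8-hydroxy C21 N-methoxy-N-methylamide | C=C[C@H]1C=C(C)[C@@H]2[C@H]([C@@H]1C(=O)N(C)OC)[C@H](O)[C@@H]3[C@@H](C)C[C@@H](C)C[C@]32C
F9 | step 19 | open aryl ether with C21 silyl ether | C=C[C@H]1C=C(C)[C@@H]2[C@H]([C@@H]1CO[Si](c1ccccc1)(c1ccccc1)C(C)(C)C)[C@H](Oc1ccc(C[C@H]4CCC(=O)N4C(=O)OC(C)(C)C)cc1)[C@@H]3[C@@H](C)C[C@@H](C)C[C@]32C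
F10 | step 19 | open aryl ether with C21 alcohol | C=C[C@H]1C=C(C)[C@@H]2[C@H]([C@@H]1CO)[C@H](Oc1ccc(C[C@H]4CCC(=O)N4C(=O)OC(C)(C)C)cc1)[C@@H]3[C@@H](C)C[C@@H](C)C[C@]32C
F11 | step 19 | open aryl ether with C21 aldehyde | C=C[C@H]1C=C(C)[C@@H]2[C@H]([C@@H]1C=O)[C@H](Oc1ccc(C[C@H]4CCC(=O)N4C(=O)OC(C)(C)C)cc1)[C@@H]3[C@@H](C)C[C@@H](C)C[C@]32C
F12 | step 19 | paracyclophane β-hydroxy lactam (C19 and C21 epimers) | C=C[C@H]1C=C(C)[C@@H]2[C@H]3[C@H](Oc4ccc(cc4)C[C@H]4CC(C(=O)N4C(=O)OC(C)(C)C)C(O)[C@H]13)[C@@H]1[C@@H](C)C[C@@H](C)C[C@]12C
A1 | alternative 1 | ring A tethered tetraene ester (Diels-Alder precursor) | COC(=O)/C=C/[C@H](O)[C@@H]1[C@@H](C)C[C@@H](C)C[C@@]1(C)/C=C(\C)/C=C/C=C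
A2 | alternative 1 | cis B/C-fused tricyclic methyl ester (required adduct) | C=C[C@H]1C=C(C)[C@@H]2[C@H]([C@@H]1C(=O)OC)[C@H](O)[C@@H]3[C@@H](C)C[C@@H](C)C[C@]32C
A3 | alternative 2 | 13-membered cyclophane enone with pendant triene | C=C/C=C/C(C)=C/[C@]1(C)C[C@H](C)C[C@H](C)[C@H]1[C@H]1Oc2ccc(cc2)C[C@@]2(O)C=C(C(=O)N2)C(=O)/C=C/1
A4 | alternative 3 | 14-membered β-keto macrolactam aldehyde | C=C[C@H]1C=C(C)[C@@H]2[C@H]3[C@H](Oc4ccc(cc4)C[C@@H](C=O)NC(=O)CC(=O)[C@H]13)[C@@H]1[C@@H](C)C[C@@H](C)C[C@]12C
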